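Start with the tank, maple.

| flask | starting material | partner | time | remark |
|---|---|---|---|---|
| cedar | 0.18 M | 0.270 M | 3.0 h | a closed flask charged with all of it at once and left for 3.0 h |
| alder | 0.18 M (fed, over 1.50 h) | 0.270 M | 3.0 h | a stirred flask in which starting material is dosed at a steady rate over 1.50 h without added volume, worked up at 3.0 h |
| elm | 0.18 M | 0.270 M (fed, over 1.50 h) | 3.0 h | a stirred flask in which partner is dosed at a steady rate over 1.50 h without added volume, worked up at 3.0 h |
| maple | 0.18 M | 0.270 M |  | one stirred flow tank at steady state, fed with the mixture as stated, mean residence time 3.0 h |

    starting material → open intermediate (k1 = 5.5 × 10⁻⁴ s⁻¹)
    partner → second intermediate (k2 = 5.9 × 10⁻⁴ s⁻¹)
    open intermediate + second intermediate → target (k3 = 0.038 M⁻¹ s⁻¹)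
    2 second intermediate → homo product (k4 = 0.034 M⁻¹ s⁻¹)
    starting material + open intermediate → side product (k5 = 0.032 M⁻¹ s⁻¹)

* the set-up with the highest share of target in all that became target or side product, at the outlet or at the end ("none" if the first two lie within 2 percentage points) (cedar / alder / elm / maple / none)
* share of target in all that became target or side product, at the outlet or at the end, cedar
* share of target in all that became target or side product, at the outlet or at the end, alder
* share of target in all that became target or side product, at the outlet or at the end, elm
* share of target in all that became target or side product, at the outlet or at the end, maple

- percentages count the starting material that a species holds: one side product counts as two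
- where a step has two of a species, its rate is k times that concentration squared, and two are used at each turn
- the stated concentrations are those of everything mixed, before any reaction; amounts are the same in each set-up
- the feed brings no volume worth counting
- run time (cedar): 3.0 h

Starting material is the limiting reagent, its charge of 0.18 M lying below the 0.270 M of partner, so its balance comes first. On the main route, with neither side product nor homo product, whatever opens ends as target and the share stands at 100 %.

Now let starting material catch open intermediate. Each open intermediate can go to target or to side product; both rates carry c(open intermediate), so it cancels in their ratio, and side product counts as two. The share being formed at any moment is c(second intermediate) / (c(second intermediate) + g·c(starting material)). Here g, the constant of the side step doubled over the constant of the target step, is 1.68, a selectivity factor. In maple, what the feed brings equals what leaves plus what reacts. Opening by itself leaves c(starting material) = 0.0259 M, and the side step can push it lower, so this is an upper limit. The same balance for partner makes 0.233 M of second intermediate per residence time. Target cannot hold more than 0.18 M, so without homo product at least 0.0534 M of second intermediate stands in the tank, and the maple share is at least 55.0 %.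

Now add homo product. If it took the whole supply, the squared rate would give c(second intermediate) = 0.0178 M, again an upper limit, and with both upper limits put in, the maple share is estimated at 29.0 %. I keep 29.0 % as my figure. At the charged c(starting material), an even split would need 0.303 M of second intermediate, more than the whole partner charge. At the maple level it needs 0.0437 M, so I expect maple to lead, and I reckon the other flasks no further.

The forecast gives 24.7 % for cedar, 25.3 % for alder, 14 % for elm and, from its solution of the steady-state balances, 32.8 % for maple, above my figure. It concludes: “Maple is best, with a clear margin over the next set-up.”

The simulation gives 25.6 % for cedar, 24.1 % for alder, 17.0 % for elm and 32.7 % for maple, so maple is best, as forecast.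

That outcome would turn if homo product were struck out: the best set-up then changes, and the maple share goes from 32.7 % to 75.1 %. Read through g, the ratio c(second intermediate)/c(starting material) at the maple outlet stands at 0.818 as run. The struck maple share lies above the floor of 55.0 %, and there the same ratio reads 5.07.

(The constants stand for no real mixture; no experiment stands behind them.)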